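The runs are calculated with constants of no real substance.

Which way of putting in the same charges left the most target at 4.0 h?

| flask | substrate | reagent | remark | time |
|---|---|---|---|---|
| south-east | 0.13 M | 1.2 equiv | run made earlier |  |
| north-west | 0.13 M | 0.80 equiv | run made earlier |  |
| south | 0.13 M | 1.8 equiv | run made earlier |  |
| Friday's | 0.13 M (fed, over 50 min) | 1.20 equiv | all else is in the flask from the start; the feed brings no volume worth counting | 4.0 h |
| Saturday's | 0.13 M | 1.20 equiv | everything together at the start | 4.0 h |
| Tuesday's | 0.13 M | 1.20 equiv (fed, over 50 min) | all else is in the flask from the start; the feed brings no volume worth counting | 4.0 h |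
| Thursday's | 0.13 M | 1.20 equiv (in portions, 5, over 50 min) | first portion at the start, last at 50 min | 4.0 h |

| run | time / h | target / % |
|---|---|---|
| south-east | 0.200 | 6 |
| south-east | 0.667 | 19 |
| south-east | 1.00 | 27 |
| south-east | 1.50 | 34 |
| south-east | 2.50 | 38 |
| south-east | 3.00 | 40 |
| south-east | 4.00 | 38 |
| north-west | 0.167 | 4 |
| north-west | 0.500 | 11 |
| north-west | 0.833 | 19 |
| north-west | 1.33 | 25 |
| north-west | 2.00 | 28 |
| north-west | 2.50 | 29 |
| north-west | 3.00 | 30 |
| south | 0.250 | 8 |
| south | 0.417 | 17 |
| south | 0.667 | 24 |
| south | 0.833 | 28 |
| south | 1.33 | 35 |
| south | 2.00 | 45 |
| south | 3.00 | 45 |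

(each reading ± 1.5 percentage points)

- the flask that comes out highest in amount of target, in percent of the substrate charged, or "all alike" when all lie within 1.5 percentage points (Friday's / Saturday's / Tuesday's / Thursday's / all alike)
- target at the end, in percent of the substrate charged, Friday's
- target at the end, in percent of the substrate charged, Saturday's
- target at the end, in percent of the substrate charged, Tuesday's
- target at the end, in percent of the substrate charged, Thursday's



I asked first what the end state was, then how fast it came. The plateaus read 30%, 40% and 45% at 0.80 equiv, 1.2 equiv and 1.8 equiv of reagent. The south reading stood higher than the north-west one, so more reagent per substrate gave more target. The pace came from the south-east run. Its gap to the plateau had shrunk to 13 percentage points at 1.00 h, which gives 1.12 /h. I call this reading λ, the rise constant: the rate at which target closes its remaining gap to the plateau.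

Then I turned the settings by hand. Time came first. A charge fed steadily over 50 min runs late by a factor L, which is exp(λ times feed time) less one, over λ times feed time. Here L is 1.66. On this reckoning the unmade share of the plateau at a time t past the end of the feed is L times exp(−λt), with t counted from the start, so 1.85% at 4.0 h. That estimate was what I gave longer stirring to add. Friday's fed its substrate into standing reagent, so the reagent per substrate present stood above the charged 1.20 equiv. The south run, richer in reagent at 1.8 equiv, had read higher than the south-east run, so I expected Friday's above Saturday's. Feeding reagent did the opposite, so I expected Tuesday's near the north-west plateau, and Thursday's with it.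

The forecast named Saturday's highest, with 38% for Friday's, 39% for Saturday's, 28% for Tuesday's and 29% for Thursday's. Its ground was that “the split depends on reagent present as substrate is consumed, not on clock time”. It put Friday's below Saturday's, where I had put it above.

Friday's gave 45.2%, Saturday's 40.6%, Tuesday's 25.9% and Thursday's 27.4%, so Friday's came out highest. The forecast stood 7.2 points low on Friday's.

    substrate + reagent ⇌ adduct (K = 47.0 /M, k = 0.00880 /M/s)
    adduct → target (k = 4.20 × 10⁻⁴ /s)
    target ⇌ isomer of the product (K = 0.680, k = 0.00350 /s)
    2 substrate → self-condensation product (k = 0.00320 /M/s)

Friday's held less self-condensation product than Saturday's at 4.00 h, 21.5% against 30.5%. Friday's had not quite come to rest. It still held 1.1% of substrate and 1.54% of adduct, and at 40.0 h it read 46.7%. That is a gain of 1.5 points, where my estimate from λ had put 0.84 points. Tuesday's read 26.3% at 40.0 h.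

On Tuesday's read at 1.0 h, λ left 54.2% of the plateau unmade, so with Tuesday's 25.9% taken as that plateau I reckoned 11.9%. That flask gave 12.0%.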